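**Plan**

1. Drimane numbering is used for the core. Ring A is C1–C5/C10 (gem‑dimethyl C4, angular‑methyl C10) and ring B is C5–C10 (C8 = CHMe, C9 = ring alkene carbon); C11 is the CCl(aryl) carbon.
2. Cuts: the two O–Si bonds; then, in one operation, C11–Cl, C9–C10 and C4–C5 (returned to C4–C10). This opens ring B and contracts ring A to a (1,2,2‑trimethylcyclopentyl)carbinyl mesylate carrying an aryl alkyne. Further cuts are C5–C6 (acid chloride + Grignard), C11–aryl (Sonogashira) and C7–C8 (malonate SN2).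
3. Enabling feature: C10 is quaternary and lies between C5–H and the CMe2 carbon C4. A 1,2‑shift of C4 from C10 to a C5 carbinyl cation therefore makes ring A from a 1,2,2‑trimethylcyclopentane and leaves the charge on C10, five atoms from alkyne carbon C9.
4. Forward ring order: cyclopentane (from camphoric acid) → ring A by one‑carbon ring expansion → ring B by 6‑exo‑dig closure onto the aryl alkyne → chloride capture of the vinyl cation, all in one cascade. The arene is bought (5‑iodovanillin).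
5. Stereochemistry: C8 comes from (S)‑but‑3‑yn‑2‑ol (SN2 inversion), the cyclopentane quaternary centre from (1S,3R)‑camphoric acid, the carbinol from a CBS reduction. The cascade relays the carbinol to C5 (inversion), sets C10 by anti capture (trans fusion) and the E‑chloroalkene by the direction of chloride approach.
6. Helpers removed: the C3 carboxyl of camphoric acid (Barton decarboxylation), the mesylate (leaves in the key step), two TBS ethers (last step).

Key step: step 15

(TBS = tert‑butyldimethylsilyl.)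

**Route**

Step 1
Reactants: 1 5‑iodovanillin (4‑hydroxy‑3‑iodo‑5‑methoxybenzaldehyde)
Product: 3 2‑iodo‑6‑methoxybenzene‑1,4‑diol, via aryl formate 2 (not isolated)
Conditions: H2O2 (30 %), NaOH, H2O/THF, 0 °C to rt; HCl work‑up under argon
Reagents that add atoms: hydrogen peroxide, OO
Why: Dakin oxidation: the peroxide adduct of the para‑hydroxybenzaldehyde rearranges by aryl migration to formate 2, which is hydrolysed in situ to the hydroquinone.

Step 2
Reactants: 3 2‑iodo‑6‑methoxybenzene‑1,4‑diol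
Product: 4 1,4‑bis(tert‑butyldimethylsilyloxy)‑2‑iodo‑6‑methoxybenzene
Conditions: TBSCl, imidazole, DMF, rt
Reagents that add atoms: tert‑butyldimethylsilyl chloride, CC(C)(C)[Si](C)(C)Cl
Why: Standard imidazole‑mediated silylation of both phenols; the aryl silyl ethers should tolerate the later Pd, Mg, borane and Lewis‑acid steps and leave with fluoride at the end.

Step 3
Reactants: 5 (S)‑but‑3‑yn‑2‑ol
Product: 6 (S)‑but‑3‑yn‑2‑yl 4‑methylbenzenesulfonate
Conditions: TsCl, Et3N, DMAP (cat.), CH2Cl2, 0 °C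
Reagents that add atoms: 4‑toluenesulfonyl chloride, Cc1ccc(cc1)S(=O)(=O)Cl
Why: O‑Sulfonylation turns the hydroxyl into a leaving group without touching the stereocentre.

Step 4
Reactants: 6 (S)‑but‑3‑yn‑2‑yl 4‑methylbenzenesulfonate; 7 dimethyl malonate
Product: 8 dimethyl (S)‑2‑(but‑3‑yn‑2‑yl)malonate
Conditions: NaH, DMF, 0 to 60 °C
Reagents that add atoms: none
Why: SN2 alkylation of the soft malonate anion at the secondary propargylic tosylate proceeds with inversion and sets the methyl‑bearing stereocentre (C8 of the target; the descriptor stays S because the priorities change).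

Step 5
Reactants: 8 dimethyl (S)‑2‑(but‑3‑yn‑2‑yl)malonate
Product: 9 methyl (S)‑3‑methylpent‑4‑ynoate
Conditions: LiCl, H2O, DMSO, 140 °C
Reagents that add atoms: none
Why: Krapcho dealkoxycarbonylation (chloride attack on a methyl ester, then loss of CO2) removes one ester and leaves the remote stereocentre alone.

Step 6
Reactants: 9 methyl (S)‑3‑methylpent‑4‑ynoate
Product: 10 (S)‑3‑methylpent‑4‑yn‑1‑ol
Conditions: LiAlH4, Et2O, 0 °C
Reagents that add atoms: none
Why: Hydride reduction of the ester to the primary alcohol; the isolated terminal alkyne is inert to LiAlH4 at 0 °C.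

Step 7
Reactants: 10 (S)‑3‑methylpent‑4‑yn‑1‑ol; 4 1,4‑bis(tert‑butyldimethylsilyloxy)‑2‑iodo‑6‑methoxybenzene
Product: 11 (S)‑5‑[2,5‑bis(tert‑butyldimethylsilyloxy)‑3‑methoxyphenyl]‑3‑methylpent‑4‑yn‑1‑ol
Conditions: Pd(PPh3)2Cl2 (cat.), CuI (cat.), Et3N, THF, 45 °C
Reagents that add atoms: none
Why: Sonogashira coupling of the terminal alkyne with the aryl iodide installs the aryl alkyne that later ends the cationic cascade; the propargylic stereocentre is not involved.

Step 8
Reactants: 11 (S)‑5‑[2,5‑bis(tert‑butyldimethylsilyloxy)‑3‑methoxyphenyl]‑3‑methylpent‑4‑yn‑1‑ol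
Product: 12 (S)‑2‑(5‑bromo‑3‑methylpent‑1‑yn‑1‑yl)‑1,4‑bis(tert‑butyldimethylsilyloxy)‑6‑methoxybenzene
Conditions: CBr4, PPh3, CH2Cl2, 0 °C
Reagents that add atoms: carbon tetrabromide, BrC(Br)(Br)Br
Why: Appel bromination of the primary alcohol runs under neutral conditions that spare the aryl silyl ethers and the alkyne.

Step 9
Reactants: 13 (1S,3R)‑(−)‑camphoric acid
Product: 14 (1S,3R)‑camphoric anhydride [(1S,5R)‑1,8,8‑trimethyl‑3‑oxabicyclo[3.2.1]octane‑2,4‑dione]
Conditions: Ac2O, reflux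
Reagents that add atoms: none
Why: Cyclodehydration of the cis‑1,3‑diacid gives the bridged anhydride, in which the two carbonyl groups differ sterically (one on a CH carbon, one on the quaternary carbon).

Step 10
Reactants: 14 (1S,3R)‑camphoric anhydride
Product: 16 (S)‑1,2,2‑trimethylcyclopentane‑1‑carboxylic acid, via Barton ester 15 (not isolated)
Conditions: 1‑hydroxypyridine‑2(1H)‑thione, DMAP (cat.), CH2Cl2, rt, dark; then t‑BuSH, hν (visible), rt
Reagents that add atoms: none
Why: The thiohydroxamic acid should open the anhydride at the less hindered carbonyl to give O‑acyl thiohydroxamate 15, and Barton reductive decarboxylation (radical chain, hydrogen transfer from the thiol) removes that carboxyl while the quaternary stereocentre stays untouched.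

Step 11
Reactants: 16 (S)‑1,2,2‑trimethylcyclopentane‑1‑carboxylic acid
Product: 17 (S)‑1,2,2‑trimethylcyclopentane‑1‑carbonyl chloride
Conditions: (COCl)2, DMF (cat.), CH2Cl2, rt
Reagents that add atoms: oxalyl chloride, O=C(Cl)C(=O)Cl
Why: Acid chloride formation through the chloroiminium catalyst works for hindered tertiary acids and there is no α‑hydrogen to epimerise.

Step 12
Reactants: 12 (S)‑2‑(5‑bromo‑3‑methylpent‑1‑yn‑1‑yl)‑1,4‑bis(tert‑butyldimethylsilyloxy)‑6‑methoxybenzene; 17 (S)‑1,2,2‑trimethylcyclopentane‑1‑carbonyl chloride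
Product: 19 (S)‑6‑[2,5‑bis(tert‑butyldimethylsilyloxy)‑3‑methoxyphenyl]‑4‑methyl‑1‑[(S)‑1,2,2‑trimethylcyclopentyl]hex‑5‑yn‑1‑one, via Grignard reagent 18 (not isolated)
Conditions: Mg, THF, rt; then CuI (10 mol %), 17, THF, −30 to 0 °C
Reagents that add atoms: none
Why: Magnesium insertion gives the primary Grignard reagent 18, and copper‑catalysed acylation by the hindered acid chloride should stop at the ketone because the neopentyl‑type carbonyl resists a second addition.

Step 13
Reactants: 19 (S)‑6‑[2,5‑bis(tert‑butyldimethylsilyloxy)‑3‑methoxyphenyl]‑4‑methyl‑1‑[(S)‑1,2,2‑trimethylcyclopentyl]hex‑5‑yn‑1‑one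
Product: 20 (1S,4S)‑6‑[2,5‑bis(tert‑butyldimethylsilyloxy)‑3‑methoxyphenyl]‑4‑methyl‑1‑[(S)‑1,2,2‑trimethylcyclopentyl]hex‑5‑yn‑1‑ol
Conditions: (R)‑2‑methyl‑CBS‑oxazaborolidine (1.0 equiv), BH3·SMe2, THF, −30 °C; MeOH quench
Reagents that add atoms: none
Why: Corey–Bakshi–Shibata reduction: the (R)‑oxazaborolidine distinguishes the tert‑alkyl (large) from the primary alkyl (small) substituent and should deliver hydride to give the (S)‑carbinol under reagent control.

Step 14
Reactants: 20 (1S,4S)‑6‑[2,5‑bis(tert‑butyldimethylsilyloxy)‑3‑methoxyphenyl]‑4‑methyl‑1‑[(S)‑1,2,2‑trimethylcyclopentyl]hex‑5‑yn‑1‑ol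
Product: 21 (1S,4S)‑6‑[2,5‑bis(tert‑butyldimethylsilyloxy)‑3‑methoxyphenyl]‑4‑methyl‑1‑[(S)‑1,2,2‑trimethylcyclopentyl]hex‑5‑yn‑1‑yl methanesulfonate
Conditions: MsCl, Et3N, CH2Cl2, −20 to 0 °C; used crude and cold
Reagents that add atoms: methanesulfonyl chloride, CS(=O)(=O)Cl
Why: Mesylation through sulfene works at the hindered alcohol with retention, and the quaternary neighbour blocks SN2 and E2 so the leaving group is kept for the cascade.

Step 15
Reactants: 21 (1S,4S)‑6‑[2,5‑bis(tert‑butyldimethylsilyloxy)‑3‑methoxyphenyl]‑4‑methyl‑1‑[(S)‑1,2,2‑trimethylcyclopentyl]hex‑5‑yn‑1‑yl methanesulfonate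
Product: 24 1,4‑bis(tert‑butyldimethylsilyloxy)‑2‑[(E)‑chloro((2S,4aS,8aS)‑2,5,5,8a‑tetramethyloctahydronaphthalen‑1(2H)‑ylidene)methyl]‑6‑methoxybenzene, via tertiary cyclohexyl cation 22 (not isolated), via aryl vinyl cation 23 (not isolated)
Conditions: TiCl4 (1.5 equiv), 2,6‑di‑tert‑butyl‑4‑methylpyridine (0.3 equiv), CH2Cl2, −78 to −30 °C
Reagents that add atoms: titanium tetrachloride, Cl[Ti](Cl)(Cl)Cl
Why: Proposed new method: TiCl4 activates the mesylate and ionization at the neopentyl‑type carbinol carbon is assisted by the anti‑periplanar 1,2‑shift of the quaternary CMe2 ring carbon (C4) from the methyl‑bearing ring carbon to the carbinol carbon, a Wagner–Meerwein ring expansion that turns the cyclopentane into the six‑membered gem‑dimethyl ring A and leaves tertiary cation 22 at the future angular carbon C10; the closest known reaction types are the solvolytic ring expansion of cyclopentylcarbinyl sulfonates and the cation–alkyne (polyene‑type) cyclization ended by chloride capture. Cation 22 is attacked by the tethered aryl alkyne at C9 in a 6‑exo‑dig closure that forms ring B, and the resulting α‑aryl vinyl cation 23, stabilised by the ortho‑silyloxy group, takes chloride from the chlorotitanate counter‑ion. C5 is set by the (S)‑carbinol configuration through inversion in the migration step, C10 by capture of the cation on the face opposite to the departing C4 from a chair‑like arrangement with the equatorial side chain (trans ring fusion), and C8 is carried unchanged from 8. The step needs migration of C4 in preference to the ring CH2 or the methyl group, which the higher migratory aptitude of the fully substituted carbon and the rotamer that keeps only H between the two ring bonds should secure. It also needs capture of 22 by the alkyne faster than proton loss or hydride shift, which the low temperature, the electron‑rich aryl alkyne and the hindered‑pyridine proton scavenger should favour. The E geometry should follow from chloride approaching the linear vinyl cation in the alkene plane past the equatorial C8–H and not past the C1 methylene next to the quaternary centre.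

Step 16
Reactants: 24 1,4‑bis(tert‑butyldimethylsilyloxy)‑2‑[(E)‑chloro((2S,4aS,8aS)‑2,5,5,8a‑tetramethyloctahydronaphthalen‑1(2H)‑ylidene)methyl]‑6‑methoxybenzene
Product: 25 2‑[(E)‑chloro((2S,4aS,8aS)‑2,5,5,8a‑tetramethyloctahydronaphthalen‑1(2H)‑ylidene)methyl]‑6‑methoxybenzene‑1,4‑diol (CNP0162917.1)
Conditions: TBAF, AcOH, degassed THF, 0 °C, argon
Reagents that add atoms: none
Why: Fluoride cleavage of the two aryl silyl ethers, buffered with acetic acid and run oxygen‑free so that the hydroquinone is not oxidised; the vinyl chloride, the alkene and the methyl ether are inert.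

**Compound list**

1 | 5‑iodovanillin (4‑hydroxy‑3‑iodo‑5‑methoxybenzaldehyde) | COc1cc(C=O)cc(I)c1O | starting material
2 | 4‑hydroxy‑3‑iodo‑5‑methoxyphenyl formate (not isolated) | COc1cc(OC=O)cc(I)c1O | intermediate
3 | 2‑iodo‑6‑methoxybenzene‑1,4‑diol | COc1cc(O)cc(I)c1O | intermediate
4 | 1,4‑bis(tert‑butyldimethylsilyloxy)‑2‑iodo‑6‑methoxybenzene | COc1cc(O[Si](C)(C)C(C)(C)C)cc(I)c1O[Si](C)(C)C(C)(C)C | intermediate
5 | (S)‑but‑3‑yn‑2‑ol | C[C@H](O)C#C | starting material
6 | (S)‑but‑3‑yn‑2‑yl 4‑methylbenzenesulfonate | C[C@H](OS(=O)(=O)c1ccc(C)cc1)C#C | intermediate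
7 | dimethyl malonate | COC(=O)CC(=O)OC | starting material
8 | dimethyl (S)‑2‑(but‑3‑yn‑2‑yl)malonate | C[C@@H](C(C(=O)OC)C(=O)OC)C#C | intermediate
9 | methyl (S)‑3‑methylpent‑4‑ynoate | C[C@@H](CC(=O)OC)C#C | intermediate
10 | (S)‑3‑methylpent‑4‑yn‑1‑ol | C[C@@H](CCO)C#C | intermediate
11 | (S)‑5‑[2,5‑bis(tert‑butyldimethylsilyloxy)‑3‑methoxyphenyl]‑3‑methylpent‑4‑yn‑1‑ol | C[C@@H](CCO)C#Cc1cc(O[Si](C)(C)C(C)(C)C)cc(OC)c1O[Si](C)(C)C(C)(C)C | intermediate
12 | (S)‑2‑(5‑bromo‑3‑methylpent‑1‑yn‑1‑yl)‑1,4‑bis(tert‑butyldimethylsilyloxy)‑6‑methoxybenzene | C[C@@H](CCBr)C#Cc1cc(O[Si](C)(C)C(C)(C)C)cc(OC)c1O[Si](C)(C)C(C)(C)C | intermediate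
13 | (1S,3R)‑(−)‑camphoric acid [(1S,3R)‑1,2,2‑trimethylcyclopentane‑1,3‑dicarboxylic acid] | C[C@]1(C(=O)O)CC[C@@H](C(=O)O)C1(C)C | starting material
14 | (1S,3R)‑camphoric anhydride [(1S,5R)‑1,8,8‑trimethyl‑3‑oxabicyclo[3.2.1]octane‑2,4‑dione] | C[C@]1(C(=O)O2)CC[C@@H](C2=O)C1(C)C | intermediate
15 | (1S,3R)‑1,2,2‑trimethyl‑3‑{[(2‑thioxopyridin‑1(2H)‑yl)oxy]carbonyl}cyclopentane‑1‑carboxylic acid (Barton ester, not isolated) | C[C@]1(C(=O)O)CC[C@@H](C(=O)On2ccccc2=S)C1(C)C | intermediate
16 | (S)‑1,2,2‑trimethylcyclopentane‑1‑carboxylic acid | C[C@]1(C(=O)O)CCCC1(C)C | intermediate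
17 | (S)‑1,2,2‑trimethylcyclopentane‑1‑carbonyl chloride | C[C@]1(C(Cl)=O)CCCC1(C)C | intermediate
18 | Grignard reagent of 12, (S)‑{5‑[2,5‑bis(tert‑butyldimethylsilyloxy)‑3‑methoxyphenyl]‑3‑methylpent‑4‑yn‑1‑yl}magnesium bromide (not isolated) | C[C@@H](CC[Mg]Br)C#Cc1cc(O[Si](C)(C)C(C)(C)C)cc(OC)c1O[Si](C)(C)C(C)(C)C | intermediate
19 | (S)‑6‑[2,5‑bis(tert‑butyldimethylsilyloxy)‑3‑methoxyphenyl]‑4‑methyl‑1‑[(S)‑1,2,2‑trimethylcyclopentyl]hex‑5‑yn‑1‑one | C[C@]1(C(=O)CC[C@H](C)C#Cc2cc(O[Si](C)(C)C(C)(C)C)cc(OC)c2O[Si](C)(C)C(C)(C)C)CCCC1(C)C | intermediate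
20 | (1S,4S)‑6‑[2,5‑bis(tert‑butyldimethylsilyloxy)‑3‑methoxyphenyl]‑4‑methyl‑1‑[(S)‑1,2,2‑trimethylcyclopentyl]hex‑5‑yn‑1‑ol | C[C@]1([C@@H](O)CC[C@H](C)C#Cc2cc(O[Si](C)(C)C(C)(C)C)cc(OC)c2O[Si](C)(C)C(C)(C)C)CCCC1(C)C | intermediate
21 | (1S,4S)‑6‑[2,5‑bis(tert‑butyldimethylsilyloxy)‑3‑methoxyphenyl]‑4‑methyl‑1‑[(S)‑1,2,2‑trimethylcyclopentyl]hex‑5‑yn‑1‑yl methanesulfonate | C[C@]1([C@@H](OS(C)(=O)=O)CC[C@H](C)C#Cc2cc(O[Si](C)(C)C(C)(C)C)cc(OC)c2O[Si](C)(C)C(C)(C)C)CCCC1(C)C | intermediate
22 | 1,3,3‑trimethylcyclohexyl cation carrying the (S)‑5‑aryl‑3‑methylpent‑4‑ynyl chain on C2 (charge at C10, ring CH configured as C5 of the target; not isolated) | C[C+]1CCCC(C)(C)[C@@H]1CC[C@H](C)C#Cc2cc(O[Si](C)(C)C(C)(C)C)cc(OC)c2O[Si](C)(C)C(C)(C)C | intermediate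
23 | α‑aryl vinyl cation of the trans‑decalin (charge at C11; not isolated) | COc1cc(O[Si](C)(C)C(C)(C)C)cc([C+]=C2[C@@H](C)CC[C@H]3C(C)(C)CCC[C@]23C)c1O[Si](C)(C)C(C)(C)C | intermediate
24 | 1,4‑bis(tert‑butyldimethylsilyloxy)‑2‑[(E)‑chloro((2S,4aS,8aS)‑2,5,5,8a‑tetramethyloctahydronaphthalen‑1(2H)‑ylidene)methyl]‑6‑methoxybenzene | COc1cc(O[Si](C)(C)C(C)(C)C)cc(/C(Cl)=C2/[C@@H](C)CC[C@H]3C(C)(C)CCC[C@]23C)c1O[Si](C)(C)C(C)(C)C | intermediate
25 | 2‑[(E)‑chloro((2S,4aS,8aS)‑2,5,5,8a‑tetramethyloctahydronaphthalen‑1(2H)‑ylidene)methyl]‑6‑methoxybenzene‑1,4‑diol | COc1cc(O)cc(/C(Cl)=C2/[C@@H](C)CC[C@H]3C(C)(C)CCC[C@]23C)c1O | target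

**Count and risks**

Total step count: 16. Longest linear sequence: 11 steps (5 → 6 → 8 → 9 → 10 → 11 → 12 → 19 → 20 → 21 → 24 → 25).

Steps most likely to fail:

1. Step 15 (proposed new method). Several processes may go wrong:
   - migration of the ring CH2 or of the methyl group in place of C4;
   - proton loss or a 1,2‑hydride shift at the tertiary cation before the alkyne arrives, which would erase the C5 information or open a 5‑exo spiro closure;
   - cis ring fusion, because the C8 methyl must sit axial and syn to the angular methyl in the closing chair;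
   - chloride capture from the wrong side of the vinyl cation;
   - Lewis‑acid loss of the silyl ethers.

   Fallback (known chemistry, no ring expansion; ring A is bought as a six‑membered ring), setting out from bromide 12 and coming back at 24. Grignard reagent 18 is added to commercial 2,4,4‑trimethylcyclohex‑2‑en‑1‑one (CC1=CC(C)(C)CCC1=O) in a copper‑catalysed asymmetric conjugate addition (CuBr·SMe2, chiral ferrocenyl diphosphine chosen for the (S) ring centre, t‑BuOMe, −78 °C). The magnesium enolate is trapped with N‑phenyl‑bis(trifluoromethanesulfonimide) to give the enol triflate (S)‑3‑{(S)‑5‑[2,5‑bis(tert‑butyldimethylsilyloxy)‑3‑methoxyphenyl]‑3‑methylpent‑4‑yn‑1‑yl}‑2,4,4‑trimethylcyclohex‑1‑en‑1‑yl trifluoromethanesulfonate F1. Palladium‑catalysed formate reduction (Pd(OAc)2, PPh3, HCO2H, Bu3N, DMF, 60 °C) should give the alkene 1,4‑bis(tert‑butyldimethylsilyloxy)‑2‑methoxy‑6‑{(S)‑3‑methyl‑5‑[(S)‑2,6,6‑trimethylcyclohex‑2‑en‑1‑yl]pent‑1‑yn‑1‑yl}benzene F2. HCl (1 equiv) with SnCl4 in CH2Cl2 at −78 °C then protonates the trisubstituted alkene to the same tertiary cation 22, and the known cation–alkyne cyclization with chloride capture leads to 24.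

2. Step 10. Opening of the anhydride may be unselective or reversible, so that the thiohydroxamate ester forms at the tertiary carboxyl or reverts to the anhydride before the radical chain starts.

   Fallback, setting out from 13 and coming back at 16. Exhaustive methylation (MeI, K2CO3, DMF) gives dimethyl (1S,3R)‑camphorate F3. One equivalent of KOH in MeOH/H2O hydrolyses only the unhindered secondary ester to (1R,3S)‑3‑(methoxycarbonyl)‑2,2,3‑trimethylcyclopentane‑1‑carboxylic acid F4. Conventional Barton decarboxylation of this single free acid ((COCl)2; sodium 2‑thioxopyridin‑1‑olate; t‑BuSH, hν) gives methyl (S)‑1,2,2‑trimethylcyclopentane‑1‑carboxylate F5. SN2 demethylation of the hindered ester (LiI, pyridine, reflux) returns acid 16.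

3. Step 13. The catalyst has to override the Felkin preference of the neighbouring quaternary stereocentre (mismatched pairing), and borane may hydroborate the aryl alkyne.

   Fallback, setting out from 16 and coming back at 20; it sets the carbinol by C–C bond formation under substrate control. LiAlH4 (THF, reflux) reduces 16 to [(S)‑1,2,2‑trimethylcyclopentyl]methanol F6. Swern oxidation gives (S)‑1,2,2‑trimethylcyclopentane‑1‑carbaldehyde F7. Grignard reagent 18 (from 12) is added at −78 °C; Felkin–Anh attack anti to the CMe2 ring carbon and past the methyl group should give the (S)‑carbinol 20 directly, and a minor epimer would be removed by chromatography.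

**Further compounds**

F1 | step 15 | (S)‑3‑{(S)‑5‑[2,5‑bis(tert‑butyldimethylsilyloxy)‑3‑methoxyphenyl]‑3‑methylpent‑4‑yn‑1‑yl}‑2,4,4‑trimethylcyclohex‑1‑en‑1‑yl trifluoromethanesulfonate | CC1=C(OS(=O)(=O)C(F)(F)F)CCC(C)(C)[C@@H]1CC[C@H](C)C#Cc2cc(O[Si](C)(C)C(C)(C)C)cc(OC)c2O[Si](C)(C)C(C)(C)C
F2 | step 15 | 1,4‑bis(tert‑butyldimethylsilyloxy)‑2‑methoxy‑6‑{(S)‑3‑methyl‑5‑[(S)‑2,6,6‑trimethylcyclohex‑2‑en‑1‑yl]pent‑1‑yn‑1‑yl}benzene | CC1=CCCC(C)(C)[C@@H]1CC[C@H](C)C#Cc2cc(O[Si](C)(C)C(C)(C)C)cc(OC)c2O[Si](C)(C)C(C)(C)C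
F3 | step 10 | dimethyl (1S,3R)‑1,2,2‑trimethylcyclopentane‑1,3‑dicarboxylate | C[C@]1(C(=O)OC)CC[C@@H](C(=O)OC)C1(C)C
F4 | step 10 | (1R,3S)‑3‑(methoxycarbonyl)‑2,2,3‑trimethylcyclopentane‑1‑carboxylic acid | C[C@]1(C(=O)OC)CC[C@@H](C(=O)O)C1(C)C
F5 | step 10 | methyl (S)‑1,2,2‑trimethylcyclopentane‑1‑carboxylate | C[C@]1(C(=O)OC)CCCC1(C)C
F6 | step 13 | [(S)‑1,2,2‑trimethylcyclopentyl]methanol | C[C@]1(CO)CCCC1(C)C
F7 | step 13 | (S)‑1,2,2‑trimethylcyclopentane‑1‑carbaldehyde | C[C@]1(C=O)CCCC1(C)C
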